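**Strategy.** Labdane numbering is used (ring A = C1–C5 + C10, ring B = C5–C10). Ring A is a heteroatom-free cyclohexane held between two quaternary carbons, C4 (gem-dimethyl) and C10 (angular methyl), so it is opened at C2–C3. Ring-closing olefin metathesis of an allyl group on C10 with the vinyl end of a 1,1-dimethylallyl group on C5 closes ring A onto an enantiopure ring B cyclohexenone and delivers the trans-decalin in one operation. The precursor is a 5,6-trans-dialkenyl cyclohex-2-enone made from (S)-carvone. Ring B is then functionalised (C17, C11, C6 oxygen) and the dienol side chain is attached by Julia–Kocienski olefination.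

Key step: step 4

Remark: carbons are referred to by labdane numbering (C17 = carbon on C8, C11–C16 = side chain, C20 = angular methyl); systematic names are in the compound list.
Assumption: the (R,R)-ligand of step 14 is taken to give the (S)-configured ether; if the sense of induction is the opposite, the enantiomeric ligand is used.

Step 1
Reactants: 1 (S)-(+)-carvone
Product: 3 (1S)-4-methyl-5-oxocyclohex-3-en-1-yl acetate, via methoxy hydroperoxide 2 (not isolated)
Conditions: O3, CH2Cl2–MeOH, −78 °C; then Ac2O, Et3N, DMAP (cat.), −78 °C → rt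
Reagents that add atoms: ozone, [O-][O+]=O
Why: Ozonolysis/Criegee rearrangement: ozone cleaves only the electron-rich isopropenyl alkene (the enone C=C is deactivated), methanol traps the carbonyl oxide as 2, and its peracetate rearranges with migration of the ring carbon to oxygen with retention, so the carvone stereocentre passes unchanged into the acetate.

Step 2
Reactants: 3 (1S)-4-methyl-5-oxocyclohex-3-en-1-yl acetate; 4 trimethyl(3-methylbut-2-en-1-yl)silane
Product: 6 (5S,6R)-6-methyl-5-(2-methylbut-3-en-2-yl)cyclohex-2-en-1-one, via Sakurai adduct 5 (not isolated)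
Conditions: TiCl4, CH2Cl2, −78 °C; aq. NaHCO3 work-up; then DBU, CH2Cl2, 0 °C → rt
Reagents that add atoms: none
Why: Hosomi–Sakurai conjugate addition followed by E1cB elimination: the allylsilane reacts through its γ-carbon and so places the 1,1-dimethylallyl group on the enone β-carbon (future C5) anti to the acetoxy group (axial attack on the half-chair with pseudo-equatorial OAc, 3,5-trans), after which DBU expels acetate to give the conjugated enone and equilibrates the methyl-bearing carbon.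

Step 3
Reactants: 6 (5S,6R)-6-methyl-5-(2-methylbut-3-en-2-yl)cyclohex-2-en-1-one
Product: 7 (5R,6R)-6-methyl-5-(2-methylbut-3-en-2-yl)-6-(prop-2-en-1-yl)cyclohex-2-en-1-one
Conditions: LiN(i-Pr)2, THF, −78 °C; allyl bromide, DMPU, −78 → −20 °C
Reagents that add atoms: allyl bromide, C=CCBr
Why: Kinetic α′-deprotonation gives the cross-conjugated lithium enolate, and alkylation anti to the neighbouring bulky 1,1-dimethylallyl group sets the quaternary carbon (future C10) with the allyl group trans to that substituent (enolate alkylation).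

Step 4
Reactants: 7 (5R,6R)-6-methyl-5-(2-methylbut-3-en-2-yl)-6-(prop-2-en-1-yl)cyclohex-2-en-1-one
Product: 8 (4aR,8aR)-5,5,8a-trimethyl-4a,5,8,8a-tetrahydronaphthalen-1(4H)-one
Conditions: second-generation Grubbs catalyst RuCl2(=CHPh)(H2IMes)(PCy3) (5 mol %), CH2Cl2 (0.005 M), 40 °C
Reagents that add atoms: none
Why: Ring-closing olefin metathesis: the ruthenium alkylidene initiates at the unhindered allyl group (future C1–C2), and the new alkylidene adds intramolecularly to the neopentyl-type vinyl group (future C3) through a ruthenacyclobutane whose cycloreversion forms the C2=C3 bond and releases ethene, which drives the reaction. The closest known reaction type is RCM to cyclohexenes that carry an allylic quaternary carbon. Ring A closes as a six-membered carbocycle by this [2+2]/retro-[2+2] sequence; the trans ring fusion follows from the trans arrangement of the two alkenyl arms in 7, established in steps 2 and 3, so no new stereocentre is created. The selectivity needed is chemoselectivity for the two terminal alkenes over the endocyclic enone alkene and over intermolecular metathesis: the electron-poor cis-disubstituted enone C=C is a poor metathesis partner, no other ring size is accessible, and high dilution together with the two flanking quaternary carbons (Thorpe–Ingold effect) favours cyclisation.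

Step 5
Reactants: 8 (4aR,8aR)-5,5,8a-trimethyl-4a,5,8,8a-tetrahydronaphthalen-1(4H)-one
Product: 9 (4aR,8aR)-2-(hydroxymethyl)-5,5,8a-trimethyl-4a,5,8,8a-tetrahydronaphthalen-1(4H)-one
Conditions: HCHO (37 % aq.), DMAP (0.3 equiv), THF–H2O, rt
Reagents that add atoms: formaldehyde, C=O
Why: Morita–Baylis–Hillman reaction: DMAP adds reversibly to the unhindered β-carbon of the enone, the enolate is hydroxymethylated at the α-carbon (future C8, installing C17) and loss of DMAP restores the enone; the isolated ring A alkene is inert and no stereocentre is formed.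

Step 6
Reactants: 9 (4aR,8aR)-2-(hydroxymethyl)-5,5,8a-trimethyl-4a,5,8,8a-tetrahydronaphthalen-1(4H)-one
Product: 10 (4aR,8aR)-2-({[tert-butyl(diphenyl)silyl]oxy}methyl)-5,5,8a-trimethyl-4a,5,8,8a-tetrahydronaphthalen-1(4H)-one
Conditions: t-BuPh2SiCl, imidazole, CH2Cl2, rt
Reagents that add atoms: tert-butyl(chloro)diphenylsilane, CC(C)(C)[Si](Cl)(c1ccccc1)c1ccccc1
Why: Imidazole-promoted silylation of the primary allylic alcohol; the tert-butyldiphenylsilyl ether is chosen to survive the organotitanium, borane, chromium and amide-base steps that follow.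

Step 7
Reactants: 10 (4aR,8aR)-2-({[tert-butyl(diphenyl)silyl]oxy}methyl)-5,5,8a-trimethyl-4a,5,8,8a-tetrahydronaphthalen-1(4H)-one
Product: 11 (4aR,8aR)-2-({[tert-butyl(diphenyl)silyl]oxy}methyl)-5,5,8a-trimethyl-4a,5,6,7,8,8a-hexahydronaphthalen-1(4H)-one
Conditions: H2 (3 atm), RhCl(PPh3)3 (10 mol %), benzene–EtOH, rt
Reagents that add atoms: none
Why: Homogeneous hydrogenation: RhCl(PPh3)3 should reduce the isolated cis-disubstituted ring A alkene but not the trisubstituted conjugated enone alkene or the allylic C–O bond, and no stereocentre is created.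

Step 8
Reactants: 11 (4aR,8aR)-2-({[tert-butyl(diphenyl)silyl]oxy}methyl)-5,5,8a-trimethyl-4a,5,6,7,8,8a-hexahydronaphthalen-1(4H)-one
Product: 12 tert-butyl{[(4aR,8aR)-5,5,8a-trimethyl-1-methylidene-1,4,4a,5,6,7,8,8a-octahydronaphthalen-2-yl]methoxy}diphenylsilane
Conditions: Cp2TiMe2, toluene, 70 °C, dark
Reagents that add atoms: dimethyltitanocene Cp2TiMe2, C[Ti](C)(C1C=CC=C1)C1C=CC=C1
Why: Petasis methylenation: thermally generated Cp2Ti=CH2 undergoes [2+2] cycloaddition/cycloreversion with the hindered ketone under non-basic conditions, so the γ-hydrogens of the enone are not touched, giving the exocyclic 1,3-diene (C9=C11).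

Step 9
Reactants: 12 tert-butyl{[(4aR,8aR)-5,5,8a-trimethyl-1-methylidene-1,4,4a,5,6,7,8,8a-octahydronaphthalen-2-yl]methoxy}diphenylsilane
Product: 14 [(1S,4aR,8aR)-2-({[tert-butyl(diphenyl)silyl]oxy}methyl)-5,5,8a-trimethyl-1,4,4a,5,6,7,8,8a-octahydronaphthalen-1-yl]methanol, via alkylborane 13 (not isolated)
Conditions: 9-BBN, THF, 0 °C → rt; then NaOH, H2O2, 0 °C → rt
Reagents that add atoms: hydrogen peroxide, OO
Why: Hydroboration–oxidation: the bulky borane adds only to the terminal 1,1-disubstituted alkene of the diene, boron to CH2 and hydrogen to the ring carbon (future C9) from the face opposite the axial angular methyl, which sets this stereocentre with the CH2OH arm equatorial and cis to the methyl; oxidation of the C–B bond proceeds with retention.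

Step 10
Reactants: 14 [(1S,4aR,8aR)-2-({[tert-butyl(diphenyl)silyl]oxy}methyl)-5,5,8a-trimethyl-1,4,4a,5,6,7,8,8a-octahydronaphthalen-1-yl]methanol
Product: 15 5-({[(1S,4aR,8aR)-2-({[tert-butyl(diphenyl)silyl]oxy}methyl)-5,5,8a-trimethyl-1,4,4a,5,6,7,8,8a-octahydronaphthalen-1-yl]methyl}sulfanyl)-1-phenyl-1H-tetrazole
Conditions: 1-phenyl-1H-tetrazole-5-thiol, PPh3, i-PrO2C–N=N–CO2i-Pr, THF, 0 °C → rt
Reagents that add atoms: 1-phenyl-1H-tetrazole-5-thiol, Sc1nnnn1-c1ccccc1
Why: Mitsunobu thioetherification: the acidic tetrazole thiol displaces the activated primary alcohol (SN2 at CH2, no stereocentre affected) and the hindered silyl ether is untouched.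

Step 11
Reactants: 15 (sulfide)
Product: 16 5-({[(1S,4aR,8aR)-2-({[tert-butyl(diphenyl)silyl]oxy}methyl)-5,5,8a-trimethyl-1,4,4a,5,6,7,8,8a-octahydronaphthalen-1-yl]methyl}sulfonyl)-1-phenyl-1H-tetrazole
Conditions: (NH4)6Mo7O24·4H2O (10 mol %), H2O2 (30 % aq.), EtOH, 0 °C → rt
Reagents that add atoms: hydrogen peroxide, OO
Why: (NH4)6Mo7O24-catalysed oxidation with H2O2 converts the sulfide into the sulfone; the trisubstituted alkene, which has no free allylic hydroxyl group, should not be epoxidised under these conditions.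

Step 12
Reactants: 16 (sulfone)
Product: 17 (4S,4aR,8aR)-3-({[tert-butyl(diphenyl)silyl]oxy}methyl)-4a,8,8-trimethyl-4-{[(1-phenyl-1H-tetrazol-5-yl)sulfonyl]methyl}-4a,5,6,7,8,8a-hexahydronaphthalen-1(4H)-one
Conditions: CrO3, 3,5-dimethylpyrazole, CH2Cl2, −20 °C
Reagents that add atoms: chromium trioxide, O=[Cr](=O)=O
Why: Allylic C–H oxidation with the CrO3–3,5-dimethylpyrazole complex: of the allylic positions only the ring methylene (future C6) can give a conjugated enone, the known outcome for 7-ene decalins and sterols (7-en-6-one formation); sulfone and silyl ether are inert to hexavalent chromium under neutral conditions.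

Step 13
Reactants: 17 (enone)
Product: 18 (1S,4S,4aR,8aR)-3-({[tert-butyl(diphenyl)silyl]oxy}methyl)-4a,8,8-trimethyl-4-{[(1-phenyl-1H-tetrazol-5-yl)sulfonyl]methyl}-1,4,4a,5,6,7,8,8a-octahydronaphthalen-1-ol
Conditions: NaBH4, CeCl3·7H2O, MeOH, −40 → 0 °C
Reagents that add atoms: none
Why: Luche 1,2-reduction: hydride attacks the carbonyl from the face opposite the angular methyl and the syn-axial methyl of the gem-dimethyl group, giving the axial allylic alcohol cis to the angular methyl, which is the C6 configuration of the target.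

Step 14
Reactants: 19 2-methyl-2-vinyloxirane (racemic); 20 (4-methoxyphenyl)methanol
Product: 21 (2S)-2-[(4-methoxyphenyl)methoxy]-2-methylbut-3-en-1-ol
Conditions: Pd2(dba)3·CHCl3 (1 mol %), (R,R)-N,N′-(cyclohexane-1,2-diyl)bis[2-(diphenylphosphino)benzamide] (3 mol %), Et3B (1 mol %), CH2Cl2, rt
Reagents that add atoms: none
Why: Palladium-catalysed dynamic kinetic asymmetric allylic etherification: both epoxide enantiomers ionise to interconverting π-allyl palladium complexes, the borate formed from Et3B, the alcohol and the pendant alkoxide delivers the nucleophile to the tertiary terminus, and the chiral ligand selects the face, setting the quaternary carbinol centre (future C13).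

Step 15
Reactants: 21 (2S)-2-[(4-methoxyphenyl)methoxy]-2-methylbut-3-en-1-ol
Product: 22 (2S)-2-[(4-methoxyphenyl)methoxy]-2-methylbut-3-enal
Conditions: Dess–Martin periodinane, NaHCO3, CH2Cl2, 0 °C → rt
Reagents that add atoms: none
Why: Dess–Martin oxidation of the primary alcohol gives the α-quaternary, non-enolisable aldehyde, so the stereocentre cannot epimerise.

Step 16
Reactants: 18 (hydroxy sulfone); 22 (2S)-2-[(4-methoxyphenyl)methoxy]-2-methylbut-3-enal
Product: 23 (1S,4S,4aS,8aR)-3-({[tert-butyl(diphenyl)silyl]oxy}methyl)-4-{(1E,3S)-3-[(4-methoxyphenyl)methoxy]-3-methylpenta-1,4-dien-1-yl}-4a,8,8-trimethyl-1,4,4a,5,6,7,8,8a-octahydronaphthalen-1-ol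
Conditions: KN(SiMe3)2 (2.2 equiv, added to 18 + 22), DME, −60 °C → rt
Reagents that add atoms: none
Why: Julia–Kocienski olefination: the first equivalent of base forms the C6 alkoxide, the second metalates the sulfone, and addition to the non-enolisable aldehyde is followed by Smiles rearrangement and anti-elimination of sulfur dioxide and tetrazolate, which should give the (E)-C11=C12 alkene typical of phenyltetrazolyl sulfones with branched partners.

Step 17
Reactants: 23 (silyl ether)
Product: 24 (1S,4S,4aS,8aR)-3-(hydroxymethyl)-4-{(1E,3S)-3-[(4-methoxyphenyl)methoxy]-3-methylpenta-1,4-dien-1-yl}-4a,8,8-trimethyl-1,4,4a,5,6,7,8,8a-octahydronaphthalen-1-ol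
Conditions: Bu4NF, THF, 0 °C → rt
Reagents that add atoms: none
Why: Fluoride-induced cleavage of the silyl ether frees the primary allylic alcohol; the benzylic ether and the alkenes are unaffected.

Step 18
Reactants: 24 (diol)
Product: 25 (1S,4S,4aS,8aR)-3-[(acetyloxy)methyl]-4-{(1E,3S)-3-[(4-methoxyphenyl)methoxy]-3-methylpenta-1,4-dien-1-yl}-4a,8,8-trimethyl-1,4,4a,5,6,7,8,8a-octahydronaphthalen-1-yl acetate
Conditions: Ac2O, pyridine, DMAP, CH2Cl2, rt
Reagents that add atoms: acetic anhydride, CC(=O)OC(C)=O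
Why: DMAP-catalysed acetylation esterifies both the primary allylic and the hindered axial secondary alcohol, while the tertiary oxygen stays masked as its 4-methoxybenzyl ether.

Step 19
Reactants: 25 (diacetate)
Product: 26 (1S,4S,4aS,8aR)-3-[(acetyloxy)methyl]-4-[(1E,3S)-3-hydroxy-3-methylpenta-1,4-dien-1-yl]-4a,8,8-trimethyl-1,4,4a,5,6,7,8,8a-octahydronaphthalen-1-yl acetate (target)
Conditions: DDQ, CH2Cl2–pH 7 buffer, 0 °C
Reagents that add atoms: none
Why: Oxidative debenzylation: DDQ abstracts hydride from the electron-rich benzylic CH2 and hydrolysis of the oxocarbenium ion releases the tertiary bis-allylic alcohol under buffered conditions that leave the allylic acetates and all stereocentres untouched.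

**Compound list**

1 | (S)-(+)-carvone, (5S)-2-methyl-5-(prop-1-en-2-yl)cyclohex-2-en-1-one | O=C1C[C@@H](C(C)=C)CC=C1C | starting material
2 | (5S)-5-(1-hydroperoxy-1-methoxyethyl)-2-methylcyclohex-2-en-1-one (both epimers at the peroxy carbon) | O=C1C[C@@H](C(C)(OC)OO)CC=C1C | intermediate (not isolated)
3 | (1S)-4-methyl-5-oxocyclohex-3-en-1-yl acetate | O=C1C[C@@H](OC(C)=O)CC=C1C | intermediate
4 | trimethyl(3-methylbut-2-en-1-yl)silane | CC(C)=CC[Si](C)(C)C | starting material
5 | (1S,5S)-4-methyl-5-(2-methylbut-3-en-2-yl)-3-oxocyclohexyl acetate (mixture at C4) | O=C1C[C@@H](OC(C)=O)C[C@H](C(C)(C)C=C)C1C | intermediate (not isolated)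
6 | (5S,6R)-6-methyl-5-(2-methylbut-3-en-2-yl)cyclohex-2-en-1-one (trans; its 6-epimer converges in step 3) | O=C1C=CC[C@H](C(C)(C)C=C)[C@H]1C | intermediate
7 | (5R,6R)-6-methyl-5-(2-methylbut-3-en-2-yl)-6-(prop-2-en-1-yl)cyclohex-2-en-1-one | O=C1C=CC[C@H](C(C)(C)C=C)[C@@]1(C)CC=C | intermediate
8 | (4aR,8aR)-5,5,8a-trimethyl-4a,5,8,8a-tetrahydronaphthalen-1(4H)-one | O=C1C=CC[C@@H]2C(C)(C)C=CC[C@@]12C | intermediate
9 | (4aR,8aR)-2-(hydroxymethyl)-5,5,8a-trimethyl-4a,5,8,8a-tetrahydronaphthalen-1(4H)-one | O=C1C(CO)=CC[C@@H]2C(C)(C)C=CC[C@@]12C | intermediate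
10 | (4aR,8aR)-2-({[tert-butyl(diphenyl)silyl]oxy}methyl)-5,5,8a-trimethyl-4a,5,8,8a-tetrahydronaphthalen-1(4H)-one | O=C1C(CO[Si](c3ccccc3)(c3ccccc3)C(C)(C)C)=CC[C@@H]2C(C)(C)C=CC[C@@]12C | intermediate
11 | (4aR,8aR)-2-({[tert-butyl(diphenyl)silyl]oxy}methyl)-5,5,8a-trimethyl-4a,5,6,7,8,8a-hexahydronaphthalen-1(4H)-one | O=C1C(CO[Si](c3ccccc3)(c3ccccc3)C(C)(C)C)=CC[C@@H]2C(C)(C)CCC[C@@]12C | intermediate
12 | tert-butyl{[(4aR,8aR)-5,5,8a-trimethyl-1-methylidene-1,4,4a,5,6,7,8,8a-octahydronaphthalen-2-yl]methoxy}diphenylsilane | C=C1C(CO[Si](c3ccccc3)(c3ccccc3)C(C)(C)C)=CC[C@@H]2C(C)(C)CCC[C@@]12C | intermediate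
13 | 9-{[(1S,4aR,8aS)-2-({[tert-butyl(diphenyl)silyl]oxy}methyl)-5,5,8a-trimethyl-1,4,4a,5,6,7,8,8a-octahydronaphthalen-1-yl]methyl}-9-borabicyclo[3.3.1]nonane | C1CC2CCCC(C1)B2C[C@@H]1C(CO[Si](c3ccccc3)(c3ccccc3)C(C)(C)C)=CC[C@@H]2C(C)(C)CCC[C@@]12C | intermediate (not isolated)
14 | [(1S,4aR,8aR)-2-({[tert-butyl(diphenyl)silyl]oxy}methyl)-5,5,8a-trimethyl-1,4,4a,5,6,7,8,8a-octahydronaphthalen-1-yl]methanol | OC[C@@H]1C(CO[Si](c3ccccc3)(c3ccccc3)C(C)(C)C)=CC[C@@H]2C(C)(C)CCC[C@@]12C | intermediate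
15 | 5-({[(1S,4aR,8aR)-2-({[tert-butyl(diphenyl)silyl]oxy}methyl)-5,5,8a-trimethyl-1,4,4a,5,6,7,8,8a-octahydronaphthalen-1-yl]methyl}sulfanyl)-1-phenyl-1H-tetrazole | c1ccccc1-n1nnnc1SC[C@@H]1C(CO[Si](c3ccccc3)(c3ccccc3)C(C)(C)C)=CC[C@@H]2C(C)(C)CCC[C@@]12C | intermediate
16 | 5-({[(1S,4aR,8aR)-2-({[tert-butyl(diphenyl)silyl]oxy}methyl)-5,5,8a-trimethyl-1,4,4a,5,6,7,8,8a-octahydronaphthalen-1-yl]methyl}sulfonyl)-1-phenyl-1H-tetrazole | c1ccccc1-n1nnnc1S(=O)(=O)C[C@@H]1C(CO[Si](c3ccccc3)(c3ccccc3)C(C)(C)C)=CC[C@@H]2C(C)(C)CCC[C@@]12C | intermediate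
17 | (4S,4aR,8aR)-3-({[tert-butyl(diphenyl)silyl]oxy}methyl)-4a,8,8-trimethyl-4-{[(1-phenyl-1H-tetrazol-5-yl)sulfonyl]methyl}-4a,5,6,7,8,8a-hexahydronaphthalen-1(4H)-one | c1ccccc1-n1nnnc1S(=O)(=O)C[C@@H]1C(CO[Si](c3ccccc3)(c3ccccc3)C(C)(C)C)=CC(=O)[C@@H]2C(C)(C)CCC[C@@]12C | intermediate
18 | (1S,4S,4aR,8aR)-3-({[tert-butyl(diphenyl)silyl]oxy}methyl)-4a,8,8-trimethyl-4-{[(1-phenyl-1H-tetrazol-5-yl)sulfonyl]methyl}-1,4,4a,5,6,7,8,8a-octahydronaphthalen-1-ol | c1ccccc1-n1nnnc1S(=O)(=O)C[C@@H]1C(CO[Si](c3ccccc3)(c3ccccc3)C(C)(C)C)=C[C@H](O)[C@@H]2C(C)(C)CCC[C@@]12C | intermediate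
19 | 2-methyl-2-vinyloxirane (racemic) | CC1(C=C)CO1 | starting material
20 | (4-methoxyphenyl)methanol | COc1ccc(CO)cc1 | starting material
21 | (2S)-2-[(4-methoxyphenyl)methoxy]-2-methylbut-3-en-1-ol | C=C[C@](C)(OCc1ccc(OC)cc1)CO | intermediate
22 | (2S)-2-[(4-methoxyphenyl)methoxy]-2-methylbut-3-enal | C=C[C@](C)(OCc1ccc(OC)cc1)C=O | intermediate
23 | (1S,4S,4aS,8aR)-3-({[tert-butyl(diphenyl)silyl]oxy}methyl)-4-{(1E,3S)-3-[(4-methoxyphenyl)methoxy]-3-methylpenta-1,4-dien-1-yl}-4a,8,8-trimethyl-1,4,4a,5,6,7,8,8a-octahydronaphthalen-1-ol | C=C[C@](C)(OCc1ccc(OC)cc1)/C=C/[C@@H]1C(CO[Si](c3ccccc3)(c3ccccc3)C(C)(C)C)=C[C@H](O)[C@@H]2C(C)(C)CCC[C@@]12C | intermediate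
24 | (1S,4S,4aS,8aR)-3-(hydroxymethyl)-4-{(1E,3S)-3-[(4-methoxyphenyl)methoxy]-3-methylpenta-1,4-dien-1-yl}-4a,8,8-trimethyl-1,4,4a,5,6,7,8,8a-octahydronaphthalen-1-ol | C=C[C@](C)(OCc1ccc(OC)cc1)/C=C/[C@@H]1C(CO)=C[C@H](O)[C@@H]2C(C)(C)CCC[C@@]12C | intermediate
25 | (1S,4S,4aS,8aR)-3-[(acetyloxy)methyl]-4-{(1E,3S)-3-[(4-methoxyphenyl)methoxy]-3-methylpenta-1,4-dien-1-yl}-4a,8,8-trimethyl-1,4,4a,5,6,7,8,8a-octahydronaphthalen-1-yl acetate | C=C[C@](C)(OCc1ccc(OC)cc1)/C=C/[C@@H]1C(COC(C)=O)=C[C@H](OC(C)=O)[C@@H]2C(C)(C)CCC[C@@]12C | intermediate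
26 | (1S,4S,4aS,8aR)-3-[(acetyloxy)methyl]-4-[(1E,3S)-3-hydroxy-3-methylpenta-1,4-dien-1-yl]-4a,8,8-trimethyl-1,4,4a,5,6,7,8,8a-octahydronaphthalen-1-yl acetate; in labdane terms (5R,6S,9S,10S,13S)-6,17-diacetoxy-ent-labda-7,11E,14-trien-13-ol | C=C[C@](C)(O)/C=C/[C@@H]1C(COC(C)=O)=C[C@H](OC(C)=O)[C@@H]2C(C)(C)CCC[C@@]12C | target

**Totals.** 19 steps in all. The longest linear sequence is 17 steps (steps 1–13 and 16–19, from carvone); the side-chain aldehyde takes 2 steps (14, 15).

**Steps most likely to fail and fallbacks**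

1. Step 2. The β-acetoxy group may be lost under the Lewis acid (elimination to the cyclohexadienone and aromatisation) before conjugate addition takes place, and facial control by the acetoxy group may be incomplete. The fallback sets out from 1 and 4 and returns at 6. Hosomi–Sakurai addition to carvone itself (TiCl4, CH2Cl2, −78 °C), where the isopropenyl group directs trans addition, should give (3S,5S)-2-methyl-3-(2-methylbut-3-en-2-yl)-5-(prop-1-en-2-yl)cyclohexan-1-one F1. Ozonolysis of the 1,1-disubstituted alkene in CH2Cl2–MeOH (one equivalent of O3, −78 °C) should give the methoxy hydroperoxide F2; selectivity over the neopentyl vinyl group is expected to be only modest. Fragmentation with FeSO4 and Cu(OAc)2 (loss of methyl acetate, copper-mediated alkene formation toward the carbonyl) should then deliver enone 6.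

2. Step 12. Site selectivity of the C–H oxidation may be poor (attack at the tertiary allylic C–H next to the sulfonylmethyl group or at the silyloxymethyl group), and over-oxidation may occur. The fallback sets out from 11 and returns at 17; the oxygen is introduced earlier by vinylogous Rubottom oxidation. t-BuMe2SiOTf/Et3N should convert enone 11, whose only acidic position is the γ-methylene, into the silyl dienol ether F3. Dimethyldioxirane should give the γ-hydroxy enone F4 (either epimer), and Et3SiCl/imidazole its triethylsilyl ether F5. The operations of steps 8 to 11 then give the diene F6, the alkylborane F7, the alcohol F8, the sulfide F9 and the sulfone F10. Pyridinium p-toluenesulfonate in MeOH removes the triethylsilyl group to give the allylic alcohol F11, and MnO2 oxidation returns to 17.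

3. Step 16. Addition of the hindered sulfonyl carbanion (present as a dianion with the C6 alkoxide) to the α-quaternary aldehyde may be slow, with self-condensation of the metalated sulfone competing. The fallback sets out from 18 and 21 and returns at 23; the polarity of the olefination is reversed. Metalation of 18 with KN(SiMe3)2 and oxidation of the carbanion with bis(trimethylsilyl) peroxide (oxidative desulfonylation) should give the aldehyde F12. Mitsunobu reaction of 21 with 1-phenyl-1H-tetrazole-5-thiol gives the sulfide F13, and oxidation with (NH4)6Mo7O24·4H2O/H2O2 the sulfone F14. Julia–Kocienski olefination of F12 with metalated F14 (KN(SiMe3)2, DME) returns to 23.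

Further compounds
F1 | step 2 | (3S,5S)-2-methyl-3-(2-methylbut-3-en-2-yl)-5-(prop-1-en-2-yl)cyclohexan-1-one (mixture at C2) | O=C1C[C@@H](C(C)=C)C[C@H](C(C)(C)C=C)C1C
F2 | step 2 | (3S,5S)-5-(1-hydroperoxy-1-methoxyethyl)-2-methyl-3-(2-methylbut-3-en-2-yl)cyclohexan-1-one | O=C1C[C@@H](C(C)(OC)OO)C[C@H](C(C)(C)C=C)C1C
F3 | step 12 | tert-butyldimethylsilyl dienol ether of 11 (C9-silyloxy 6,8-diene) | CC(C)(C)[Si](C)(C)OC1=C(CO[Si](c3ccccc3)(c3ccccc3)C(C)(C)C)C=C[C@@H]2C(C)(C)CCC[C@@]12C
F4 | step 12 | 11 bearing a hydroxyl group at the γ-carbon (future C6, either epimer) | O=C1C(CO[Si](c3ccccc3)(c3ccccc3)C(C)(C)C)=CC(O)[C@@H]2C(C)(C)CCC[C@@]12C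
F5 | step 12 | triethylsilyl ether of F4 | O=C1C(CO[Si](c3ccccc3)(c3ccccc3)C(C)(C)C)=CC(O[Si](CC)(CC)CC)[C@@H]2C(C)(C)CCC[C@@]12C
F6 | step 12 | 12 bearing a triethylsilyloxy group at C6 | C=C1C(CO[Si](c3ccccc3)(c3ccccc3)C(C)(C)C)=CC(O[Si](CC)(CC)CC)[C@@H]2C(C)(C)CCC[C@@]12C
F7 | step 12 | 13 bearing a triethylsilyloxy group at C6 | C1CC2CCCC(C1)B2C[C@@H]1C(CO[Si](c3ccccc3)(c3ccccc3)C(C)(C)C)=CC(O[Si](CC)(CC)CC)[C@@H]2C(C)(C)CCC[C@@]12C
F8 | step 12 | 14 bearing a triethylsilyloxy group at C6 | OC[C@@H]1C(CO[Si](c3ccccc3)(c3ccccc3)C(C)(C)C)=CC(O[Si](CC)(CC)CC)[C@@H]2C(C)(C)CCC[C@@]12C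
F9 | step 12 | 15 bearing a triethylsilyloxy group at C6 | c1ccccc1-n1nnnc1SC[C@@H]1C(CO[Si](c3ccccc3)(c3ccccc3)C(C)(C)C)=CC(O[Si](CC)(CC)CC)[C@@H]2C(C)(C)CCC[C@@]12C
F10 | step 12 | 16 bearing a triethylsilyloxy group at C6 | c1ccccc1-n1nnnc1S(=O)(=O)C[C@@H]1C(CO[Si](c3ccccc3)(c3ccccc3)C(C)(C)C)=CC(O[Si](CC)(CC)CC)[C@@H]2C(C)(C)CCC[C@@]12C
F11 | step 12 | 16 bearing a hydroxyl group at C6 (either epimer) | c1ccccc1-n1nnnc1S(=O)(=O)C[C@@H]1C(CO[Si](c3ccccc3)(c3ccccc3)C(C)(C)C)=CC(O)[C@@H]2C(C)(C)CCC[C@@]12C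
F12 | step 16 | (1S,4S,4aR,8aR)-2-({[tert-butyl(diphenyl)silyl]oxy}methyl)-4-hydroxy-5,5,8a-trimethyl-1,4,4a,5,6,7,8,8a-octahydronaphthalene-1-carbaldehyde (C11 aldehyde) | O=C[C@@H]1C(CO[Si](c3ccccc3)(c3ccccc3)C(C)(C)C)=C[C@H](O)[C@@H]2C(C)(C)CCC[C@@]12C
F13 | step 16 | 5-({(2S)-2-[(4-methoxyphenyl)methoxy]-2-methylbut-3-en-1-yl}sulfanyl)-1-phenyl-1H-tetrazole | C=C[C@](C)(OCc1ccc(OC)cc1)CSc1nnnn1-c1ccccc1
F14 | step 16 | 5-({(2S)-2-[(4-methoxyphenyl)methoxy]-2-methylbut-3-en-1-yl}sulfonyl)-1-phenyl-1H-tetrazole | C=C[C@](C)(OCc1ccc(OC)cc1)CS(=O)(=O)c1nnnn1-c1ccccc1
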